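Read all the runs as pieces of one curve.

| flask | L | E | time |
|---|---|---|---|
| violet | 0.120 M |  |  |
| red | 0.0600 M |  |  |
| teal | 0.180 M |  |  |
| blue | 0.120 M | 0.0360 M |  |
| green | 0.120 M |  | 150 h |

| run | time / h | [E] / M |
|---|---|---|
| violet run | 1.5 | 0.0054 |
| violet run | 2.6 | 0.0103 |
| violet run | 4.4 | 0.0189 |
| violet run | 7.6 | 0.0288 |
| violet run | 13 | 0.0435 |
| violet run | 22 | 0.0622 |
| violet run | 38 | 0.0822 |
| red run | 1.5 | 0.0017 |
| red run | 2.6 | 0.0044 |
| red run | 4.4 | 0.0074 |
| red run | 7.6 | 0.0108 |
| red run | 13 | 0.0177 |
| red run | 22 | 0.0280 |
| red run | 38 | 0.0374 |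
| teal run | 1.5 | 0.0113 |
| teal run | 2.6 | 0.0186 |
| teal run | 4.4 | 0.0304 |
| teal run | 7.6 | 0.0489 |
| teal run | 13 | 0.0723 |
| teal run | 22 | 0.1014 |
| teal run | 38 | 0.1309 |
| blue run | 1.5 | 0.0411 |
| blue run | 2.6 | 0.0453 |
| blue run | 4.4 | 0.0549 |
| blue run | 7.6 | 0.0651 |
| blue run | 13 | 0.0814 |
| blue run | 22 | 0.0988 |
| blue run | 38 | 0.1193 |

(each reading ± 6 × 10⁻⁴ M)

1. how the opening rate goes with [L] round the charge of the violet run: the exponent of the rate at two percent of L gone to E (one fixed amount of E, the same in the runs compared)
2. the red run starts with 0.0600 M less of L than the violet run, and with no E. Compared where both hold the same amount of L, once fifteen percent of what the red run was charged with has turned into E, is the red run faster, slower or alike (within a tenth)?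
3. E in the green run at 150 h, as a share of the L charged

- Overall: L -> E.
- Constant volume, constant temperature.
- A reading of a species includes what of it is bound.
- An order is taken over about fifteen percent of the charge, up and down.

1. Start from the blue run. At 38 h, less its added E, it stands at 0.0833 M, against 0.0822 M in the violet run. So I treat the rate as a function of c_L and ignore c_E.

2. The violet run takes 20.9 h to use up 0.0600 M and reach the red charge: call this the head start, the hours one flask needs to arrive at another's charge. After it the two runs should coincide, so I expect the red-violet comparison to come out alike.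

3. The green run is charged like the violet run. It reaches the last red reading after the head start plus 38 h, which leaves 91.1 h.

4. Over the last interval, ln c_L falls by 0.0217 h⁻¹ in the red run, around 0.0273 M. In the violet run it falls by 0.0265 h⁻¹, around 0.0478 M. A line through both reaches 0.0153 h⁻¹ at zero c_L; call that the floor.

5. First extreme: the red value holds to the end, and the green run gives 97.4 %.

6. Second extreme: the floor applies at once, and the green run gives 95.3 %.

7. The constant should slide from the first value towards the second as c_L falls, so I commit to the middle, 96.4 %.

The forecast gives 1.4, alike and 97.5 %, on the ground that “Integrating to 150 h leaves L ≈ 0.003 M”. My middle is lower than its share.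

The flask gives 1.4, alike and 96.5 %, so all three forecast values stand, the share within its margin.

    2 L ⇌ L2, settled at all times (1.700 M⁻¹)
    L2 → E + L (0.2160 h⁻¹)
    L → E (0.01577 h⁻¹)

The green share leaves 0.00414 M of c_L, so after 20.9 h plus 38 h the mean constant reads 0.0186 h⁻¹, under the red value and over the floor. The teal half time should be its head start to the violet charge plus the violet quarter time: 10.2 h plus 8.05 h gives 18.2 h, against 18.1 h in the teal run. Take away the conversion of L into E, and the green run ends at 83.9 % instead of 96.5 %.

All runs were computed on assumed constants, noise included.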